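The route rests on cutting the sp2–sp3 bond between C4 of the cyclohexene ring and C1'' of the 4-methylpent-3-enyl chain (C1 bears the aryl ketone, C6 the phenyl group, C3=C4 is the ring alkene). A nickel-electrocatalytic decarboxylative coupling joins a regiodefined C3=C4 enol triflate to the primary radical released from a redox-active ester of 5-methylhex-4-enoic acid. One operation installs the whole side chain and leaves the trisubstituted ring alkene exactly at C3=C4. The precursor is an enantiopure 6-phenylcyclohex-3-ene with the triflate at C4 and two methyl esters at C1, which are later turned into the trans aryl ketone.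

Key step: step 7

Remark on descriptors: the target is trans-(1R,6R); in the geminal diesters the same spatial arrangement at C6 is named S, only because C1 then outranks phenyl in the CIP order.

Remark on aryl regiochemistry: n-BuLi would metalate 1-methoxy-3,5-bis(methoxymethoxy)benzene between its two OMOM groups and so lead to a 2,6-dihydroxy-4-methoxyphenyl ketone, an isomer of the target; that site is therefore blocked with a trimethylsilyl group (steps 12 and 13), which is lost again in the last step.

Assumption: the cinchona primary amine of step 1 is used as whichever pseudoenantiomer gives the R adduct (both are available); the sense is to be checked at compound 3 by optical rotation.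

**Step 1**
Reactants: 1 (E)-4-phenylbut-3-en-2-one; 2 dimethyl malonate
Product: 3 dimethyl 2-[(1R)-3-oxo-1-phenylbutyl]propanedioate
Conditions: 9-amino-9-deoxy-epi-quinine or its quinidine-derived pseudoenantiomer (20 mol %, the one giving the R adduct), PhCO2H (40 mol %), THF, rt
Reagents that add atoms: none
Why: Organocatalytic asymmetric Michael addition: the primary amine condenses with the enone to a chiral iminium ion whose cinchona scaffold shields one face of the β-carbon while the quinuclidine nitrogen delivers the malonate, so the new benzylic stereocentre (the future C6) is set as R by the catalyst.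

**Step 2**
Reactants: 3 dimethyl 2-[(1R)-3-oxo-1-phenylbutyl]propanedioate
Product: 5 dimethyl 2-[(1S)-3-oxo-1-phenylbutyl]-2-(prop-2-en-1-yl)propanedioate, via sodium malonate enolate 4 (not isolated)
Conditions: NaH (1.05 equiv), THF, 0 °C; then allyl bromide, 0 °C to rt
Reagents that add atoms: allyl bromide, C=CCBr
Why: Malonate alkylation: NaH removes only the doubly activated malonate C–H and the soft enolate is C-allylated by SN2 attack at low temperature, which makes C1 quaternary, removes its acidic hydrogen for the next step and leaves the benzylic centre untouched.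

**Step 3**
Reactants: 5 dimethyl 2-[(1S)-3-oxo-1-phenylbutyl]-2-(prop-2-en-1-yl)propanedioate
Product: 6 dimethyl 2-[(1S)-1-phenyl-3-(triethylsilyloxy)but-3-en-1-yl]-2-(prop-2-en-1-yl)propanedioate
Conditions: Et3SiCl, then LiN(i-Pr)2 added last, THF, −78 °C; aq. NaHCO3 work-up
Reagents that add atoms: chlorotriethylsilane, CC[Si](Cl)(CC)CC
Why: Kinetic enolate formation with in situ O-silylation: the bulky amide deprotonates the unhindered methyl group and not the CH2 next to the congested benzylic carbon, and the silyl chloride already present traps the lithium enolate before it can equilibrate, attack an ester (Claisen-type closure) or expel the malonate.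

**Step 4**
Reactants: 6 dimethyl 2-[(1S)-1-phenyl-3-(triethylsilyloxy)but-3-en-1-yl]-2-(prop-2-en-1-yl)propanedioate
Product: 7 dimethyl (6S)-6-phenyl-4-(triethylsilyloxy)cyclohex-3-ene-1,1-dicarboxylate
Conditions: second-generation Grubbs catalyst (5 mol %), degassed toluene, 70 °C
Reagents that add atoms: none
Why: Ring-closing metathesis of a silyl enol ether with a terminal alkene: the ruthenium carbene loads on the allyl group and closes onto the 1,1-disubstituted enol ether, helped by the geminal diester (Thorpe–Ingold effect), to give the six-membered ring with the enol ether double bond fixed at C3=C4.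

**Step 5**
Reactants: 7 dimethyl (6S)-6-phenyl-4-(triethylsilyloxy)cyclohex-3-ene-1,1-dicarboxylate
Product: 8 dimethyl (6S)-6-phenyl-4-(trifluoromethanesulfonyloxy)cyclohex-3-ene-1,1-dicarboxylate
Conditions: CsF, PhNTf2, DME, rt
Reagents that add atoms: N-phenylbis(trifluoromethanesulfonimide), O=S(=O)(N(c1ccccc1)S(=O)(=O)C(F)(F)F)C(F)(F)F
Why: Fluoride-induced desilylation with in situ O-triflation: CsF cleaves the Si–O bond to the regiodefined enolate, which PhNTf2 sulfonylates at oxygen in the aprotic medium before any proton transfer can move the double bond, and the conditions spare the two esters that an alkyllithium could attack.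

**Step 6**
Reactants: 9 5-methylhex-4-enoic acid
Product: 10 1,3-dioxoisoindolin-2-yl 5-methylhex-4-enoate
Conditions: N-hydroxyphthalimide, N,N'-diisopropylcarbodiimide, DMAP (cat.), CH2Cl2, rt
Reagents that add atoms: N-hydroxyphthalimide, O=C1c2ccccc2C(=O)N1O
Why: Carbodiimide (Steglich-type) esterification: the O-acylisourea formed from the acid is intercepted, with DMAP as acyl-transfer catalyst, by the N–OH nucleophile to give the redox-active ester without touching the trisubstituted alkene.

**Step 7**
Reactants: 8 dimethyl (6S)-6-phenyl-4-(trifluoromethanesulfonyloxy)cyclohex-3-ene-1,1-dicarboxylate; 10 1,3-dioxoisoindolin-2-yl 5-methylhex-4-enoate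
Product: 11 dimethyl (6S)-4-(4-methylpent-3-en-1-yl)-6-phenylcyclohex-3-ene-1,1-dicarboxylate
Conditions: NiBr2(glyme) (20 mol %), 2,2'-bipyridine (20 mol %), LiBr, AgNO3 (0.3 equiv), 10 (2 equiv), DMF, rt, undivided cell, Mg anode, reticulated vitreous carbon cathode, constant current
Reagents that add atoms: none
Why: Cathodic reduction of the bipyridine-bound divalent nickel gives low-valent nickel that inserts into the C4–O bond of enol triflate 8 (bromide from LiBr takes the place of triflate on the metal), while single-electron reduction of ester 10 expels CO2 and phthalimide anion and leaves the primary 4-methylpent-3-enyl radical, which the alkenylnickel species captures before reductive elimination forms C4–C1''. The closest known reaction type is the nickel-electrocatalytic decarboxylative alkenylation of N-hydroxyphthalimide esters with alkenyl halides, a reductive cross-electrophile coupling. No ring is closed and no stereocentre is formed; C6 lies outside the reacting centres and carries no acidic hydrogen, so its configuration is carried through. The step needs cross-coupling to win over radical dimerisation and triflate homocoupling, which is secured by current-limited radical generation, an excess of 10 and the sacrificial magnesium anode in an undivided cell. It also needs the alkene to stay in place, which the substrate secures because the C3=C4 position was written into the enol triflate and substitution at the sp2 carbon does not move it. The homoallyl radical can close only to a cyclopropylcarbinyl radical that reopens to the same chain, so no isomeric side chain can arise.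

**Step 8**
Reactants: 11 dimethyl (6S)-4-(4-methylpent-3-en-1-yl)-6-phenylcyclohex-3-ene-1,1-dicarboxylate
Product: 12 methyl (6R)-4-(4-methylpent-3-en-1-yl)-6-phenylcyclohex-3-ene-1-carboxylate as a mixture of C1 epimers
Conditions: LiCl, H2O (2 equiv), DMSO, 150 °C
Reagents that add atoms: none
Why: Krapcho dealkoxycarbonylation: chloride demethylates one ester by SN2 attack, the carboxylate loses CO2 and the resulting ester enolate is protonated by water, which removes one ester cleanly but creates the C1 stereocentre without control (corrected in step 9).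

**Step 9**
Reactants: 12 methyl (6R)-4-(4-methylpent-3-en-1-yl)-6-phenylcyclohex-3-ene-1-carboxylate as a mixture of C1 epimers
Product: 13 methyl (1R,6R)-4-(4-methylpent-3-en-1-yl)-6-phenylcyclohex-3-ene-1-carboxylate
Conditions: NaOMe (0.3 equiv), MeOH, 50 °C
Reagents that add atoms: none
Why: Base-mediated epimerisation under thermodynamic control: reversible formation of the ester enolate at C1 with the matching alkoxide should funnel the mixture to the trans isomer, in which CO2Me and phenyl are both pseudo-equatorial on the cyclohexene half-chair, so the fixed C6 centre dictates the 1R configuration and residual cis ester can be separated and resubmitted.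

**Step 10**
Reactants: 13 methyl (1R,6R)-4-(4-methylpent-3-en-1-yl)-6-phenylcyclohex-3-ene-1-carboxylate
Product: 14 (1R,6R)-4-(4-methylpent-3-en-1-yl)-6-phenylcyclohex-3-ene-1-carbaldehyde
Conditions: i-Bu2AlH (1.1 equiv), toluene, −78 °C; MeOH quench at −78 °C, then aq. potassium sodium tartrate
Reagents that add atoms: none
Why: Partial hydride reduction of an ester: at −78 °C the aluminium hemiacetal formed by one hydride transfer is stable and releases the aldehyde only on work-up, so over-reduction and epimerisation of the α-centre are avoided.

**Step 11**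
Reactants: 15 5-methoxyresorcinol
Product: 16 1-methoxy-3,5-bis(methoxymethoxy)benzene
Conditions: NaH, MeOCH2Cl, DMF, 0 °C to rt
Reagents that add atoms: chloromethyl methyl ether, COCCl
Why: Williamson-type O-alkylation: both phenoxides react with the reactive α-chloro ether to give the bis-acetal, which protects the phenols and provides the directing groups for metalation.

**Step 12**
Reactants: 16 1-methoxy-3,5-bis(methoxymethoxy)benzene
Product: 18 [4-methoxy-2,6-bis(methoxymethoxy)phenyl]trimethylsilane, via doubly flanked aryllithium 17 (not isolated)
Conditions: n-BuLi, THF, 0 °C; then Me3SiCl, −78 °C to rt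
Reagents that add atoms: chlorotrimethylsilane, C[Si](C)(C)Cl
Why: Directed ortho-metalation followed by silylation: the hydrogen between the two OMOM groups is removed first because two chelating groups flank it, and trapping with Me3SiCl blocks this position so that the next metalation must occur next to the methoxy group.

**Step 13**
Reactants: 18 [4-methoxy-2,6-bis(methoxymethoxy)phenyl]trimethylsilane; 14 (1R,6R)-4-(4-methylpent-3-en-1-yl)-6-phenylcyclohex-3-ene-1-carbaldehyde
Product: 20 [6-methoxy-2,4-bis(methoxymethoxy)-3-(trimethylsilyl)phenyl][(1R,6R)-4-(4-methylpent-3-en-1-yl)-6-phenylcyclohex-3-en-1-yl]methanol (both carbinol epimers), via silyl-blocked aryllithium 19 (not isolated)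
Conditions: 18 (1.5 equiv), n-BuLi (1.4 equiv), TMEDA, THF, 0 °C; then 14, −78 to −20 °C; H2O
Reagents that add atoms: none
Why: Directed ortho-metalation and 1,2-addition of an aryllithium to an aldehyde: with the doubly activated site blocked, lithiation can occur only at the two symmetry-equivalent positions flanked by OMe and OMOM, which gives the oxygenation pattern of the target, and the carbinol stereocentre formed on addition is uncontrolled and irrelevant because it is oxidised in step 14.

**Step 14**
Reactants: 20 [6-methoxy-2,4-bis(methoxymethoxy)-3-(trimethylsilyl)phenyl][(1R,6R)-4-(4-methylpent-3-en-1-yl)-6-phenylcyclohex-3-en-1-yl]methanol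
Product: 21 [6-methoxy-2,4-bis(methoxymethoxy)-3-(trimethylsilyl)phenyl][(1R,6R)-4-(4-methylpent-3-en-1-yl)-6-phenylcyclohex-3-en-1-yl]methanone
Conditions: Dess–Martin periodinane, pyridine, CH2Cl2, 0 °C to rt
Reagents that add atoms: none
Why: Dess–Martin oxidation: the secondary benzylic alcohol is oxidised under buffered, non-acidic conditions that leave the two alkenes, the acetals, the aryl–silicon bond and the α-stereocentre (already in its stable trans arrangement) unchanged.

**Step 15**
Reactants: 21 [6-methoxy-2,4-bis(methoxymethoxy)-3-(trimethylsilyl)phenyl][(1R,6R)-4-(4-methylpent-3-en-1-yl)-6-phenylcyclohex-3-en-1-yl]methanone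
Product: 22 (2,4-dihydroxy-6-methoxyphenyl)[(1R,6R)-4-(4-methylpent-3-en-1-yl)-6-phenylcyclohex-3-en-1-yl]methanone (CNP0142503.1)
Conditions: 3 M aq. HCl, MeOH, 40 °C
Reagents that add atoms: none
Why: Acid-catalysed acetal cleavage with concurrent protodesilylation: both MOM ethers are solvolysed, and the silyl-bearing carbon, flanked by two hydroxyl groups and para to the methoxy group, is protonated at the ipso position (β-silicon-stabilised arenium ion) and loses silicon, while C1 stays trans because that is the thermodynamically preferred arrangement.

**Compound list**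

1 | (E)-4-phenylbut-3-en-2-one | CC(=O)/C=C/c1ccccc1 | starting material
2 | dimethyl malonate | COC(=O)CC(=O)OC | starting material
3 | dimethyl 2-[(1R)-3-oxo-1-phenylbutyl]propanedioate | CC(=O)C[C@H](C(C(=O)OC)C(=O)OC)c1ccccc1 | intermediate
4 | sodium enolate of 3 at the malonate carbon (not isolated) | [Na+].CC(=O)C[C@H]([C-](C(=O)OC)C(=O)OC)c1ccccc1 | intermediate
5 | dimethyl 2-[(1S)-3-oxo-1-phenylbutyl]-2-(prop-2-en-1-yl)propanedioate | CC(=O)C[C@H](C(CC=C)(C(=O)OC)C(=O)OC)c1ccccc1 | intermediate
6 | dimethyl 2-[(1S)-1-phenyl-3-(triethylsilyloxy)but-3-en-1-yl]-2-(prop-2-en-1-yl)propanedioate | C=C(O[Si](CC)(CC)CC)C[C@H](C(CC=C)(C(=O)OC)C(=O)OC)c1ccccc1 | intermediate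
7 | dimethyl (6S)-6-phenyl-4-(triethylsilyloxy)cyclohex-3-ene-1,1-dicarboxylate | COC(=O)C1(C(=O)OC)CC=C(O[Si](CC)(CC)CC)C[C@H]1c1ccccc1 | intermediate
8 | dimethyl (6S)-6-phenyl-4-(trifluoromethanesulfonyloxy)cyclohex-3-ene-1,1-dicarboxylate | COC(=O)C1(C(=O)OC)CC=C(OS(=O)(=O)C(F)(F)F)C[C@H]1c1ccccc1 | intermediate
9 | 5-methylhex-4-enoic acid | CC(C)=CCCC(=O)O | starting material
10 | 1,3-dioxoisoindolin-2-yl 5-methylhex-4-enoate | CC(C)=CCCC(=O)ON1C(=O)c2ccccc2C1=O | intermediate
11 | dimethyl (6S)-4-(4-methylpent-3-en-1-yl)-6-phenylcyclohex-3-ene-1,1-dicarboxylate | COC(=O)C1(C(=O)OC)CC=C(CCC=C(C)C)C[C@H]1c1ccccc1 | intermediate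
12 | methyl (6R)-4-(4-methylpent-3-en-1-yl)-6-phenylcyclohex-3-ene-1-carboxylate, mixture of C1 epimers | COC(=O)C1CC=C(CCC=C(C)C)C[C@H]1c1ccccc1 | intermediate
13 | methyl (1R,6R)-4-(4-methylpent-3-en-1-yl)-6-phenylcyclohex-3-ene-1-carboxylate | COC(=O)[C@@H]1CC=C(CCC=C(C)C)C[C@H]1c1ccccc1 | intermediate
14 | (1R,6R)-4-(4-methylpent-3-en-1-yl)-6-phenylcyclohex-3-ene-1-carbaldehyde | O=C[C@@H]1CC=C(CCC=C(C)C)C[C@H]1c1ccccc1 | intermediate
15 | 5-methoxyresorcinol | COc1cc(O)cc(O)c1 | starting material
16 | 1-methoxy-3,5-bis(methoxymethoxy)benzene | COCOc1cc(OC)cc(OCOC)c1 | intermediate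
17 | [4-methoxy-2,6-bis(methoxymethoxy)phenyl]lithium (not isolated) | [Li]c1c(OCOC)cc(OC)cc1OCOC | intermediate
18 | [4-methoxy-2,6-bis(methoxymethoxy)phenyl]trimethylsilane | COCOc1cc(OC)cc(OCOC)c1[Si](C)(C)C | intermediate
19 | [6-methoxy-2,4-bis(methoxymethoxy)-3-(trimethylsilyl)phenyl]lithium (not isolated) | [Li]c1c(OC)cc(OCOC)c([Si](C)(C)C)c1OCOC | intermediate
20 | [6-methoxy-2,4-bis(methoxymethoxy)-3-(trimethylsilyl)phenyl][(1R,6R)-4-(4-methylpent-3-en-1-yl)-6-phenylcyclohex-3-en-1-yl]methanol, both carbinol epimers | COc1cc(OCOC)c([Si](C)(C)C)c(OCOC)c1C(O)[C@@H]1CC=C(CCC=C(C)C)C[C@H]1c1ccccc1 | intermediate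
21 | [6-methoxy-2,4-bis(methoxymethoxy)-3-(trimethylsilyl)phenyl][(1R,6R)-4-(4-methylpent-3-en-1-yl)-6-phenylcyclohex-3-en-1-yl]methanone | COc1cc(OCOC)c([Si](C)(C)C)c(OCOC)c1C(=O)[C@@H]1CC=C(CCC=C(C)C)C[C@H]1c1ccccc1 | intermediate
22 | (2,4-dihydroxy-6-methoxyphenyl)[(1R,6R)-4-(4-methylpent-3-en-1-yl)-6-phenylcyclohex-3-en-1-yl]methanone | COc1cc(O)cc(O)c1C(=O)[C@@H]1CC=C(CCC=C(C)C)C[C@H]1c1ccccc1 | target

**Step count and risks**

Total steps: 15. Longest linear sequence: 12 steps (steps 1 to 5, 7 to 10 and 13 to 15).

Steps most likely to fail:

1. Step 7. Insertion of nickel into the enol triflate may not keep pace with radical formation, so that the radical is lost to dimerisation or hydrogen abstraction and the triflate is returned or reduced. The fallback makes the same C4–C1'' bond by a palladium-catalysed Negishi coupling. It sets out from triflate 8, which is treated with (4-methylpent-3-en-1-yl)zinc bromide F1 (from commercial 5-bromo-2-methylpent-2-ene, Zn dust and LiCl in THF) and PdCl2(dppf) in THF at 50 °C. It comes back to the route at diester 11.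

2. Step 13. The hindered, strongly basic aryllithium may enolise the α-branched aldehyde instead of adding to it, or the second metalation may be incomplete, so that aldehyde is returned. The fallback joins the same two fragments by an acylative Negishi coupling. It sets out from ester 13, which is saponified (LiOH, THF/H2O) to (1R,6R)-4-(4-methylpent-3-en-1-yl)-6-phenylcyclohex-3-ene-1-carboxylic acid F2 and converted with oxalyl chloride and catalytic DMF into (1R,6R)-4-(4-methylpent-3-en-1-yl)-6-phenylcyclohex-3-ene-1-carbonyl chloride F3. Aryllithium 19 is transmetalated with ZnCl2 to [6-methoxy-2,4-bis(methoxymethoxy)-3-(trimethylsilyl)phenyl]zinc chloride F4, which is coupled with F3 using Pd(PPh3)4 in THF. This gives ketone 21 directly, where the route is rejoined; steps 10 and 14 are then not needed.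

3. Step 15. Acid strong enough to drive the protodesilylation may also add methanol or water to the two trisubstituted alkenes, or cyclise them, before silicon is lost. The fallback removes silicon by nucleophilic fluoride attack in a separate operation, so that acid is needed only for acetal exchange. It sets out from ketone 21, which with Bu4NF in THF at 60 °C should give [2-methoxy-4,6-bis(methoxymethoxy)phenyl][(1R,6R)-4-(4-methylpent-3-en-1-yl)-6-phenylcyclohex-3-en-1-yl]methanone F5. Mild acetal exchange (pyridinium p-toluenesulfonate, MeOH, 50 °C) then leads back to the route at target 22.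

**Further compounds**

F1 | step 7 | (4-methylpent-3-en-1-yl)zinc bromide | CC(C)=CCC[Zn]Br
F2 | step 13 | (1R,6R)-4-(4-methylpent-3-en-1-yl)-6-phenylcyclohex-3-ene-1-carboxylic acid | OC(=O)[C@@H]1CC=C(CCC=C(C)C)C[C@H]1c1ccccc1
F3 | step 13 | (1R,6R)-4-(4-methylpent-3-en-1-yl)-6-phenylcyclohex-3-ene-1-carbonyl chloride | ClC(=O)[C@@H]1CC=C(CCC=C(C)C)C[C@H]1c1ccccc1
F4 | step 13 | [6-methoxy-2,4-bis(methoxymethoxy)-3-(trimethylsilyl)phenyl]zinc chloride | Cl[Zn]c1c(OC)cc(OCOC)c([Si](C)(C)C)c1OCOC
F5 | step 15 | [2-methoxy-4,6-bis(methoxymethoxy)phenyl][(1R,6R)-4-(4-methylpent-3-en-1-yl)-6-phenylcyclohex-3-en-1-yl]methanone | COc1cc(OCOC)cc(OCOC)c1C(=O)[C@@H]1CC=C(CCC=C(C)C)C[C@H]1c1ccccc1
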